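## The problem

Pseudopentafuhalol D (24) is a linear chain of five benzene rings joined only by four diaryl ether oxygens and carrying thirteen free phenolic hydroxyls. Lettered A to E from the 2,4,6-trihydroxyphenyl end to the 3,4,5-trihydroxyphenyl end, the rings are connected A–O–B–O–C–O–D–O–E. There is no stereocentre and no carbon–carbon bond between rings, so the task is purely regiochemical: each of the seventeen oxygens must be placed by construction, because all five rings are too electron-rich for late electrophilic substitution to tell their positions apart. Two ether carbons are the hard ones. In ring B the carbon bound to the ring C oxygen lies between the ring A ether carbon and a hydroxylated carbon. In ring D the carbon bound to the ring E oxygen lies between the ring C ether carbon and the first of three contiguous hydroxylated carbons. Both are electron-rich and doubly ortho-substituted, the worst case for metal-mediated etherification. The free polyphenol (a phloroglucinol ring, a catechol unit in ring C, pyrogallol units in rings D and E) oxidises readily in air and base, so all hydroxyls travel as methyl ethers and are released only in the last, acidic step. The feature that invites a special solution is ring D: its two ether oxygens sit on adjacent carbons C1 (to ring C) and C2 (to ring E), and C2 is flanked on its other side by the C3 oxygen. These two carbons map onto the triple bond of 3,4,5-trimethoxybenzyne, whose single flanking methoxy group tells a nucleophile and an electrophile where to go.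

## Retrosynthesis

**24 ⇒ 23.** The thirteen O–CH3 bonds are cut last. Methyl is preferred to benzyl as the general mask because it survives hydrogenolysis, organolithium reagents, fluoride and hot basic copper catalysis, all of which the route needs. The tridecamethyl ether 23 is a stable, chromatographable compound; the forward step asks BBr3 to cleave thirteen aryl methyl ethers without touching the four diaryl ether bonds.

**23 ⇒ 16 + 22.** The bond between the ring C oxygen and the doubly flanked ring B carbon is cut. Cutting here rather than at A–O–B or D–O–E divides the molecule into a three-ring phenol (16) and a two-ring iodide (22), the most convergent split. The phenol oxygen of 16 has two CH neighbours, so all the steric burden lies on the iodide. The forward reaction is an Ullmann etherification of a 2,6-dioxygenated aryl iodide, a coupling type used in this compound class.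

**16 ⇒ 15 ⇒ 14 + 1.** The benzyl–oxygen bond is cut (unmasking of the ring C phenol), then the bond between the ring E oxygen and ring D C2. Ring E then comes from purchasable 3,4,5-trimethoxyphenol (1). What remains is iodide 14, which carries its leaving group exactly at the flanked ring D carbon. Hydrogenolysis must follow the copper step so that the iodide is gone before Pd and H2 are used.

**14 ⇒ 5 + 10 (key disconnection).** Two bonds at adjacent ring D carbons are cut together: C1–O to ring C and C2–I. This leads to aryne 12, released from silyl triflate 5, to the phenoxide of 10 and to an iodine donor. The stepwise neighbours are worse. Iodination of the halogen-free diaryl ether could not discriminate the equally activated CH positions of rings C and D, and directed lithiation would compete with the benzylic and ring C protons. Both precursors are monocyclic. The forward reaction must deliver oxygen to the aryne carbon remote from methoxy, and iodine transfer to the resulting aryl anion must outrun protonation.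

**5 ⇒ 2 ⇒ 1.** The C–Si and O–S bonds of 5 are cut back to bromophenol 2 by the standard silylation, retro-Brook and triflation sequence. Compound 2 comes from 1 by bromination at its only kind of ring CH, so ring E and ring D share one starting material.

**10 ⇒ 9 ⇒ 8 ⇒ 6.** The free hydroxyl of 10 is traced to the C–Br bond of 9, the benzyl ether to phenol 8, and that phenol to the formyl group of 3-bromo-4,5-dimethoxybenzaldehyde (6) by Baeyer–Villiger oxidation. Compound 6 already holds the 1,2,3,5 pattern with three different handles on the right carbons: the formyl carbon becomes the benzyloxy carbon and the bromine becomes the hydroxyl that attacks the aryne. The aldehyde is consumed first, so no formyl group has to pass through a basic alkoxide or hydroxide coupling.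

**22 ⇒ 20 ⇒ 18 + 19; 18 ⇒ 17.** The C–I bond of 22 is traced to the C–Br bond of 20 through aryllithium 21. The A–O–B bond is cut to 2,4,6-trimethoxyphenol (19) and dihalide 18, and 18 to 1-iodo-3,5-dimethoxybenzene (17). The halogen must be set on ring B before ring A is attached, because ring A would compete in any later halogenation. Bromine is the spectator that survives an iodide-selective Ullmann coupling and is then exchanged for iodine.

## Roads not taken

**Alternative 1:** Ring B would be built around a pre-formed A–O–B ether. The cut runs through ring B carbon–carbon bonds back to 4-(benzyloxy)-3-methoxy-4-[1-(2,4,6-trimethoxyphenoxy)ethenyl]cyclobut-2-en-1-one A1.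
- Key step: heating A1 should open the four-membered ring to a dienylketene, which closes by 6π-electrocyclisation between the ketene carbon and the vinyl CH2 and tautomerises to 4-(benzyloxy)-3-methoxy-5-(2,4,6-trimethoxyphenoxy)phenol A2.
- Merits: all four ring B oxygens arrive differentiated and regiochemically fixed, and the crowded A–O–B ether is never made by coupling at an aromatic carbon. The thermal ring expansion of 4-alkenylcyclobutenones is an established reaction class, so this key step is more certain than the one chosen. After debenzylation, A2 would offer the B–O–C junction as a hindered phenol meeting an unhindered halide, a better polarity than the hindered iodide 22 of step 12.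
- Weak points: A1 needs a multistep preparation (a vinyl ether of a 2,6-disubstituted phenol, its α-metalation, addition to a four-membered diketone, O-benzylation of a tertiary alcohol). The free hydroxyl of A2 must still be methylated. Nothing is gained for ring D, whose adjacent ethers would still have to be made one by one at a doubly flanked carbon.
- Comparison: the chosen plan is less certain at its key step. Against that it installs both ring D substituents in one operation and keeps every fragment within three steps of a purchasable arene.

**Alternative 2:** Ring A would be made last in biomimetic fashion. The cut is the C6–C1 bond of a triketide, leading back to 6-{3-[2-(benzyloxy)-3,5-dimethoxyphenoxy]-2-oxopropyl}-2,2-dimethyl-4H-1,3-dioxin-4-one A3.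
- Key step: NaOMe in methanol should open A3 to methyl 6-[2-(benzyloxy)-3,5-dimethoxyphenoxy]-3,5-dioxohexanoate A4. Its C6 enolate attacks the ester carbonyl and the ring aromatises to 2-[2-(benzyloxy)-3,5-dimethoxyphenoxy]benzene-1,3,5-triol A5.
- Merits: the A–O–B ether is formed as a simple alkyl aryl ether without any metal, and ring A arrives with its three hydroxyls free, which would spare three of the thirteen demethylations. In mildness and in this saving the road is better than the chosen one.
- Weak points: the carbon that must act as nucleophile is the oxygen-substituted, more hindered C6, and 3,5-dioxo esters tend to close through oxygen to 4-hydroxy-2-pyranones. The free phloroglucinol ring of A5 is nucleophilic at carbon and oxygen and would not survive three further copper-mediated etherifications. It would have to be re-methylated, which cancels the saving, or ring A would have to be built at the very end on a four-ring chain carrying the sensitive dioxinone.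
- Comparison: this road spends its key step on a ring that is purchasable as 19 and leaves the two crowded ether carbons of rings B and D untouched. The chosen plan spends its key step on ring D, where classical chemistry is weakest.

**Alternative 3:** Ring E would be grown onto the ring D oxygen by a Danheiser benzannulation. The cut runs through ring E carbon–carbon bonds back to 1-(benzyloxy)-2-(ethynyloxy)-3,4,5-trimethoxybenzene A6 and 3-ethoxy-4-methoxycyclobut-2-en-1-one A7.
- Key step: on heating, A7 opens to a vinylketene that adds across the alkyne of A6 (carbonyl carbon to the CH terminus, α-carbon to the oxygen-bearing carbon). Ring opening and 6π-closure then give 5-[6-(benzyloxy)-2,3,4-trimethoxyphenoxy]-3-ethoxy-2-methoxyphenol A8.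
- Merits: the D–O–E ether at the doubly flanked ring D carbon is made from a phenol oxygen, so the Ullmann coupling at a di-ortho-substituted iodide that the chosen route faces in step 7 is avoided. In this respect the road is better, and its regiochemistry is fixed by the cycloaddition.
- Weak points: ring E is the simplest ring of the target and is purchasable as 1. A6 is a pentaoxygenated arene with three kinds of oxygen substituent and needs a long synthesis of its own, including the conversion of a hindered phenol into an ethynyl ether. A7 is not trivial, the new hydroxyl of A8 must be methylated, and the ring C–ring D ether is still to be made.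
- Comparison: the chosen plan answers with one step that forms the C–O–D ether and marks the ring E carbon together, and it keeps the commercial ring E phenol. Its step 7 is the price, and a fallback for it is provided.

Key step: step 6

Remark on availability and masking: compounds 1, 6, 17 and 19 are taken to be purchasable; all hydroxyls are carried as methyl ethers and the ring C oxygen destined for ring B as a benzyl ether.

## Route

Step 1
Reactants: 1 3,4,5-trimethoxyphenol
Product: 2 2-bromo-3,4,5-trimethoxyphenol
Conditions: NBS (1.0 equiv), CH2Cl2, −78 °C → 0 °C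
Reagents that add atoms: N-bromosuccinimide, O=C1CCC(=O)N1Br
Why: Electrophilic aromatic bromination; the two ring CH positions of 1 are equivalent and ortho to the hydroxyl, so only the degree of bromination needs control, and one equivalent at low temperature should stop at the monobromide.

Step 2
Reactants: 2 2-bromo-3,4,5-trimethoxyphenol
Product: 5 3,4,5-trimethoxy-2-(trimethylsilyl)phenyl trifluoromethanesulfonate, via (2-bromo-3,4,5-trimethoxyphenoxy)trimethylsilane 3 (not isolated), via lithium 3,4,5-trimethoxy-2-(trimethylsilyl)phenoxide 4 (not isolated)
Conditions: HMDS, THF, 65 °C, then evaporation; nBuLi, THF, −78 °C; Tf2O, −78 °C → rt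
Reagents that add atoms: hexamethyldisilazane, C[Si](C)(C)N[Si](C)(C)C; trifluoromethanesulfonic anhydride, O=S(=O)(OS(=O)(=O)C(F)(F)F)C(F)(F)F
Why: O-Silylation, bromine–lithium exchange with retro-Brook (1,3 O-to-C) silyl migration and O-triflation form the standard one-flask route from ortho-bromophenols to ortho-silylaryl triflates; the methoxy groups are inert to it.

Step 3
Reactants: 6 3-bromo-4,5-dimethoxybenzaldehyde
Product: 8 3-bromo-4,5-dimethoxyphenol, via 3-bromo-4,5-dimethoxyphenyl formate 7 (not isolated)
Conditions: mCPBA, CH2Cl2, 0 °C → rt; then K2CO3 (cat.), MeOH, rt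
Reagents that add atoms: 3-chloroperoxybenzoic acid, OOC(=O)c1cccc(Cl)c1
Why: Baeyer–Villiger (Dakin-type) oxidation of an electron-rich benzaldehyde; the para-methoxy group favours aryl over hydride migration, and the aryl formate is methanolysed in the same flask.

Step 4
Reactants: 8 3-bromo-4,5-dimethoxyphenol
Product: 9 5-(benzyloxy)-1-bromo-2,3-dimethoxybenzene
Conditions: BnBr, K2CO3, DMF, rt
Reagents that add atoms: benzyl bromide, BrCc1ccccc1
Why: Williamson etherification of an unhindered phenol; the aryl bromide is inert under these conditions.

Step 5
Reactants: 9 5-(benzyloxy)-1-bromo-2,3-dimethoxybenzene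
Product: 10 5-(benzyloxy)-2,3-dimethoxyphenol
Conditions: Pd2(dba)3 (2 mol%), tBuXPhos (8 mol%), KOH, 1,4-dioxane/H2O, 100 °C; then aq. HCl
Reagents that add atoms: potassium hydroxide, [K+].[OH-]
Why: Pd-catalysed hydroxylation of an aryl bromide with hydroxide (zerovalent palladium with a bulky biarylphosphine); ortho-alkoxy aryl bromides are suitable substrates and benzyl and methyl ethers are untouched.

Step 6
Reactants: 5 3,4,5-trimethoxy-2-(trimethylsilyl)phenyl trifluoromethanesulfonate; 10 5-(benzyloxy)-2,3-dimethoxyphenol
Product: 14 5-(benzyloxy)-1-(2-iodo-3,4,5-trimethoxyphenoxy)-2,3-dimethoxybenzene, via potassium 5-(benzyloxy)-2,3-dimethoxyphenoxide 11 (not isolated), via 3,4,5-trimethoxybenzyne 12 (not isolated), via 6-[5-(benzyloxy)-2,3-dimethoxyphenoxy]-2,3,4-trimethoxyphenylpotassium 13 (not isolated)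
Conditions: 10, KH (1.0 equiv), THF, 0 °C; then 18-crown-6, C4F9I (3 equiv), KF, slow addition of 5, THF, 0 °C → rt, dark
Reagents that add atoms: nonafluoro-1-iodobutane, FC(F)(F)C(F)(F)C(F)(F)C(F)(F)I
Why: Proposed new method: fluoride attacks the silicon of 5 and triflate departs to give aryne 12; phenoxide 11 adds to the aryne carbon remote from the flanking methoxy group, because the in-plane carbanion of 13 then develops next to the inductively withdrawing C3 oxygen, and 13 abstracts iodine from C4F9I, the released perfluorobutyl anion being expected to collapse to octafluorobut-1-ene and fluoride. The closest known reaction types are three-component couplings of arynes from ortho-silylaryl triflates with nitrogen or sulfur nucleophiles and halogen-atom donors, and the two-component O-arylation of phenols by 3-alkoxyarynes, which shows the same sense of addition. No ring closes and no stereocentre forms. The step needs regioselectivity (oxygen at the distal aryne carbon, iodine at the proximal one), which the single methoxy group beside the triple bond secures. It also needs iodine transfer to outrun protonation, which is secured by forming 11 with KH so that the only by-product, hydrogen, leaves the flask, by using THF in place of the more acidic acetonitrile, and by an excess of the iodine donor. Exclusion of light should suppress radical perfluoroalkylation of the phenoxide, and slow addition of 5 keeps the aryne concentration low so that 13 meets C4F9I before a second aryne.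

Step 7
Reactants: 14 5-(benzyloxy)-1-(2-iodo-3,4,5-trimethoxyphenoxy)-2,3-dimethoxybenzene; 1 3,4,5-trimethoxyphenol
Product: 15 5-(benzyloxy)-2,3-dimethoxy-1-[3,4,5-trimethoxy-2-(3,4,5-trimethoxyphenoxy)phenoxy]benzene
Conditions: CuI (20 mol%), picolinic acid (40 mol%), K3PO4, DMSO, 100 °C, Ar
Reagents that add atoms: none
Why: Ullmann-type diaryl ether synthesis with monovalent copper and picolinic acid, a system suited to hindered partners; the phenol 1 is unhindered and used in excess, and couplings of 2,6-dioxygenated aryl halides with such phenols are the classical entry to this compound class.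

Step 8
Reactants: 15 5-(benzyloxy)-2,3-dimethoxy-1-[3,4,5-trimethoxy-2-(3,4,5-trimethoxyphenoxy)phenoxy]benzene
Product: 16 3,4-dimethoxy-5-[3,4,5-trimethoxy-2-(3,4,5-trimethoxyphenoxy)phenoxy]phenol
Conditions: H2 (1 atm), Pd/C, EtOAc/MeOH, rt
Reagents that add atoms: none
Why: Hydrogenolysis of a benzyl aryl ether; methyl and diaryl ethers are stable and no halogen remains in the molecule at this stage.

Step 9
Reactants: 17 1-iodo-3,5-dimethoxybenzene
Product: 18 2-bromo-1-iodo-3,5-dimethoxybenzene
Conditions: NBS (1.0 equiv), MeCN, 0 °C → rt
Reagents that add atoms: N-bromosuccinimide, O=C1CCC(=O)N1Br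
Why: Electrophilic aromatic bromination; 1-substituted 3,5-dimethoxybenzenes are halogenated at C2, para to one methoxy group, in preference to the more shielded C4 between the two methoxy groups.

Step 10
Reactants: 18 2-bromo-1-iodo-3,5-dimethoxybenzene; 19 2,4,6-trimethoxyphenol
Product: 20 2-(2-bromo-3,5-dimethoxyphenoxy)-1,3,5-trimethoxybenzene
Conditions: CuI (10 mol%), picolinic acid (20 mol%), K3PO4, DMSO, 80 °C, Ar
Reagents that add atoms: none
Why: Chemoselective Ullmann etherification at the C–I bond in the presence of C–Br; the iodide has only one ortho substituent and is meta to both methoxy groups, and the picolinic acid system accepts 2,6-disubstituted phenols as nucleophiles.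

Step 11
Reactants: 20 2-(2-bromo-3,5-dimethoxyphenoxy)-1,3,5-trimethoxybenzene
Product: 22 2-(2-iodo-3,5-dimethoxyphenoxy)-1,3,5-trimethoxybenzene, via [2,4-dimethoxy-6-(2,4,6-trimethoxyphenoxy)phenyl]lithium 21 (not isolated)
Conditions: nBuLi, THF, −78 °C; then I2, −78 °C → rt
Reagents that add atoms: iodine, II
Why: Bromine–lithium exchange followed by iodinolysis; at −78 °C the exchange is much faster than deprotonation of ring A, and the aryllithium flanked by two oxygens is stable.

Step 12
Reactants: 16 3,4-dimethoxy-5-[3,4,5-trimethoxy-2-(3,4,5-trimethoxyphenoxy)phenoxy]phenol; 22 2-(2-iodo-3,5-dimethoxyphenoxy)-1,3,5-trimethoxybenzene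
Product: 23 1,3,5-trimethoxy-2-{2-[3,4-dimethoxy-5-[3,4,5-trimethoxy-2-(3,4,5-trimethoxyphenoxy)phenoxy]phenoxy]-3,5-dimethoxyphenoxy}benzene (tridecamethyl ether of 24)
Conditions: CuI (30 mol%), picolinic acid (60 mol%), K3PO4, DMSO, 110 °C, Ar
Reagents that add atoms: none
Why: Ullmann-type diaryl ether synthesis of the same kind as step 7; the phenol oxygen of 16 has two CH neighbours, so only the iodide is hindered, and the iodide 22 is used in excess.

Step 13
Reactants: 23 tridecamethyl ether of 24
Product: 24 pseudopentafuhalol D
Conditions: BBr3 (large excess), CH2Cl2, −78 °C → rt; then MeOH, H2O, under Ar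
Reagents that add atoms: none
Why: Lewis acid-mediated cleavage of aryl methyl ethers with BBr3; bromide attacks only the methyl carbons, so the four diaryl ether bonds are retained, and acidic, oxygen-free work-up protects the polyphenol.

## Compound list

1 | 3,4,5-trimethoxyphenol | COc1cc(O)cc(OC)c1OC | starting material
2 | 2-bromo-3,4,5-trimethoxyphenol | COc1cc(O)c(Br)c(OC)c1OC | intermediate
3 | (2-bromo-3,4,5-trimethoxyphenoxy)trimethylsilane | COc1cc(O[Si](C)(C)C)c(Br)c(OC)c1OC | intermediate
4 | lithium 3,4,5-trimethoxy-2-(trimethylsilyl)phenoxide | COc1cc([O-])c([Si](C)(C)C)c(OC)c1OC.[Li+] | intermediate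
5 | 3,4,5-trimethoxy-2-(trimethylsilyl)phenyl trifluoromethanesulfonate | COc1cc(OS(=O)(=O)C(F)(F)F)c([Si](C)(C)C)c(OC)c1OC | intermediate
6 | 3-bromo-4,5-dimethoxybenzaldehyde | COc1cc(C=O)cc(Br)c1OC | starting material
7 | 3-bromo-4,5-dimethoxyphenyl formate | COc1cc(OC=O)cc(Br)c1OC | intermediate
8 | 3-bromo-4,5-dimethoxyphenol | COc1cc(O)cc(Br)c1OC | intermediate
9 | 5-(benzyloxy)-1-bromo-2,3-dimethoxybenzene | COc1cc(OCc2ccccc2)cc(Br)c1OC | intermediate
10 | 5-(benzyloxy)-2,3-dimethoxyphenol | COc1cc(OCc2ccccc2)cc(O)c1OC | intermediate
11 | potassium 5-(benzyloxy)-2,3-dimethoxyphenoxide | COc1cc(OCc2ccccc2)cc([O-])c1OC.[K+] | intermediate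
12 | 3,4,5-trimethoxybenzyne (1,2-didehydro-3,4,5-trimethoxybenzene) | COC1=CC#CC(OC)=C1OC | intermediate
13 | 6-[5-(benzyloxy)-2,3-dimethoxyphenoxy]-2,3,4-trimethoxyphenylpotassium | COc1cc(OCc2ccccc2)cc(Oc2cc(OC)c(OC)c(OC)[c-]2)c1OC.[K+] | intermediate
14 | 5-(benzyloxy)-1-(2-iodo-3,4,5-trimethoxyphenoxy)-2,3-dimethoxybenzene | COc1cc(OCc2ccccc2)cc(Oc2cc(OC)c(OC)c(OC)c2I)c1OC | intermediate
15 | 5-(benzyloxy)-2,3-dimethoxy-1-[3,4,5-trimethoxy-2-(3,4,5-trimethoxyphenoxy)phenoxy]benzene | COc1cc(OCc2ccccc2)cc(Oc2cc(OC)c(OC)c(OC)c2Oc2cc(OC)c(OC)c(OC)c2)c1OC | intermediate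
16 | 3,4-dimethoxy-5-[3,4,5-trimethoxy-2-(3,4,5-trimethoxyphenoxy)phenoxy]phenol | COc1cc(O)cc(Oc2cc(OC)c(OC)c(OC)c2Oc2cc(OC)c(OC)c(OC)c2)c1OC | intermediate
17 | 1-iodo-3,5-dimethoxybenzene | COc1cc(I)cc(OC)c1 | starting material
18 | 2-bromo-1-iodo-3,5-dimethoxybenzene | COc1cc(I)c(Br)c(OC)c1 | intermediate
19 | 2,4,6-trimethoxyphenol | COc1cc(OC)c(O)c(OC)c1 | starting material
20 | 2-(2-bromo-3,5-dimethoxyphenoxy)-1,3,5-trimethoxybenzene | COc1cc(OC)c(Br)c(Oc2c(OC)cc(OC)cc2OC)c1 | intermediate
21 | [2,4-dimethoxy-6-(2,4,6-trimethoxyphenoxy)phenyl]lithium | COc1cc(OC)c([Li])c(Oc2c(OC)cc(OC)cc2OC)c1 | intermediate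
22 | 2-(2-iodo-3,5-dimethoxyphenoxy)-1,3,5-trimethoxybenzene | COc1cc(OC)c(I)c(Oc2c(OC)cc(OC)cc2OC)c1 | intermediate
23 | 1,3,5-trimethoxy-2-{2-[3,4-dimethoxy-5-[3,4,5-trimethoxy-2-(3,4,5-trimethoxyphenoxy)phenoxy]phenoxy]-3,5-dimethoxyphenoxy}benzene | COc1cc(OC)c(Oc2cc(OC)cc(OC)c2Oc2cc(OC)c(OC)c(Oc3cc(OC)c(OC)c(OC)c3Oc3cc(OC)c(OC)c(OC)c3)c2)c(OC)c1 | intermediate
24 | pseudopentafuhalol D | Oc1cc(O)c(Oc2cc(O)cc(O)c2Oc2cc(O)c(O)c(Oc3cc(O)c(O)c(O)c3Oc3cc(O)c(O)c(O)c3)c2)c(O)c1 | target

## Step count and risk

Total: 13 steps. Longest linear sequence: 8 steps (from 6 through steps 3, 4, 5, 6, 7, 8, 12 and 13). The ring D branch from 1 (steps 1 and 2) and the A–B branch from 17 (steps 9 to 11) join it at steps 6 and 12.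

**Step 6 (key step, proposed new method).**
- What may go wrong: protonation of aryl anion 13 by adventitious water or silanol before iodine transfer, which would lose the iodine handle. Also possible are addition of 13 to a second aryne, carbon- instead of oxygen-arylation of the phenoxide, and light-induced radical perfluoroalkylation of the electron-rich phenoxide by the iodine donor.
- Fallback by known chemistry, from 10 back to 14: purchased 5-iodo-1,2,3-trimethoxybenzene F1 is brominated with NBS at its only kind of ring CH to give 2-bromo-1-iodo-3,4,5-trimethoxybenzene F2. A CuI/picolinic acid Ullmann coupling of F2 with 10, selective for the C–I bond, gives 5-(benzyloxy)-1-(2-bromo-3,4,5-trimethoxyphenoxy)-2,3-dimethoxybenzene F3. Bromine–lithium exchange with nBuLi at −78 °C and quenching with I2 returns to the route at 14.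

**Step 7.**
- What may go wrong: slow oxidative addition at the electron-rich, doubly ortho-substituted C–I bond, so that hydrodeiodination and oxidation of the phenol win.
- Fallback, from 14 back to 15, reversing the polarity of the D–O–E bond: iodine–magnesium exchange on 14 with iPrMgCl·LiCl, borylation with B(OMe)3 and oxidation with H2O2 give 6-[5-(benzyloxy)-2,3-dimethoxyphenoxy]-2,3,4-trimethoxyphenol F4. Its phenoxide is then O-arylated by the aryne released from 5 with CsF in acetonitrile. In this two-component mode protonation of the aryl anion is the wanted outcome, and the flanking methoxy group again places the oxygen so that the 3,4,5-trimethoxyphenyl ether 15 results.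

**Step 12.**
- What may go wrong: the same reluctance of a 2,6-dioxygenated aryl iodide toward copper, now with two large partners, so that conversion stalls and 22 is reduced.
- Fallback, from 20 and 16 back to 23, again reversing polarity: 20 is lithiated as in step 11, borylated with B(OMe)3 and oxidised with H2O2 to 2,4-dimethoxy-6-(2,4,6-trimethoxyphenoxy)phenol F5. Phenol 16 is converted with Tf2O and pyridine into 3,4-dimethoxy-5-[3,4,5-trimethoxy-2-(3,4,5-trimethoxyphenoxy)phenoxy]phenyl trifluoromethanesulfonate F6, which carries its leaving group at an unhindered carbon. A Pd-catalysed C–O coupling of F5 with F6 (Pd(OAc)2, tBuXPhos, K3PO4, toluene, 100 °C) would then give 23.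

**Step 13.**
- What may go wrong: incomplete cleavage of thirteen methyl ethers, giving mixtures of partially methylated polyphenols, and oxidative loss of the free polyphenol during isolation.
- Fallback, from 23 back to 24 by a derivatise-and-release detour: the crude BBr3 product is peracetylated at once with Ac2O and pyridine to the tridecaacetate of pseudopentafuhalol D F7. This is air-stable and can be purified on silica, where under-cleaved material separates and can be resubmitted. Deacetylation with catalytic K2CO3 in degassed methanol then releases 24.

## Further compounds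

F1 | step 6 | 5-iodo-1,2,3-trimethoxybenzene | COc1cc(I)cc(OC)c1OC
F2 | step 6 | 2-bromo-1-iodo-3,4,5-trimethoxybenzene | COc1cc(I)c(Br)c(OC)c1OC
F3 | step 6 | 5-(benzyloxy)-1-(2-bromo-3,4,5-trimethoxyphenoxy)-2,3-dimethoxybenzene | COc1cc(OCc2ccccc2)cc(Oc2cc(OC)c(OC)c(OC)c2Br)c1OC
F4 | step 7 | 6-[5-(benzyloxy)-2,3-dimethoxyphenoxy]-2,3,4-trimethoxyphenol | COc1cc(OCc2ccccc2)cc(Oc2cc(OC)c(OC)c(OC)c2O)c1OC
F5 | step 12 | 2,4-dimethoxy-6-(2,4,6-trimethoxyphenoxy)phenol | COc1cc(OC)c(O)c(Oc2c(OC)cc(OC)cc2OC)c1
F6 | step 12 | 3,4-dimethoxy-5-[3,4,5-trimethoxy-2-(3,4,5-trimethoxyphenoxy)phenoxy]phenyl trifluoromethanesulfonate | COc1cc(OS(=O)(=O)C(F)(F)F)cc(Oc2cc(OC)c(OC)c(OC)c2Oc2cc(OC)c(OC)c(OC)c2)c1OC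
F7 | step 13 | tridecaacetate of pseudopentafuhalol D | CC(=O)Oc1cc(OC(C)=O)c(Oc2cc(OC(C)=O)cc(OC(C)=O)c2Oc2cc(OC(C)=O)c(OC(C)=O)c(Oc3cc(OC(C)=O)c(OC(C)=O)c(OC(C)=O)c3Oc3cc(OC(C)=O)c(OC(C)=O)c(OC(C)=O)c3)c2)c(OC(C)=O)c1
A1 | alternative 1 | 4-(benzyloxy)-3-methoxy-4-[1-(2,4,6-trimethoxyphenoxy)ethenyl]cyclobut-2-en-1-one | COC1=CC(=O)C1(OCc2ccccc2)C(=C)Oc3c(OC)cc(OC)cc3OC
A2 | alternative 1 | 4-(benzyloxy)-3-methoxy-5-(2,4,6-trimethoxyphenoxy)phenol | COc1cc(O)cc(Oc2c(OC)cc(OC)cc2OC)c1OCc1ccccc1
A3 | alternative 2 | 6-{3-[2-(benzyloxy)-3,5-dimethoxyphenoxy]-2-oxopropyl}-2,2-dimethyl-4H-1,3-dioxin-4-one | CC1(C)OC(=O)C=C(CC(=O)COc2cc(OC)cc(OC)c2OCc2ccccc2)O1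
A4 | alternative 2 | methyl 6-[2-(benzyloxy)-3,5-dimethoxyphenoxy]-3,5-dioxohexanoate | COC(=O)CC(=O)CC(=O)COc1cc(OC)cc(OC)c1OCc1ccccc1
A5 | alternative 2 | 2-[2-(benzyloxy)-3,5-dimethoxyphenoxy]benzene-1,3,5-triol | Oc1cc(O)c(Oc2cc(OC)cc(OC)c2OCc2ccccc2)c(O)c1
A6 | alternative 3 | 1-(benzyloxy)-2-(ethynyloxy)-3,4,5-trimethoxybenzene | C#COc1c(OCc2ccccc2)cc(OC)c(OC)c1OC
A7 | alternative 3 | 3-ethoxy-4-methoxycyclobut-2-en-1-one | CCOC1=CC(=O)C1OC
A8 | alternative 3 | 5-[6-(benzyloxy)-2,3,4-trimethoxyphenoxy]-3-ethoxy-2-methoxyphenol | CCOc1cc(Oc2c(OCc3ccccc3)cc(OC)c(OC)c2OC)cc(O)c1OC
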